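C1 is the benzylic carbinol carbon (O1, ring A = 4-hydroxy-2-methoxyphenyl), C2 the acyloxy carbon (O2), C3 the CH2 to ring B (prenylphenol), and ring C is the syringyl ring. The SMILES reads (1S,2R), the erythro series.
Retrosynthesis cuts, in order: the three ArO–Si bonds; the C(=O)–C(aryl) bond of the syringate (ring C aryllithium plus a carbonyl carbon already tied to O1 and O2 as a cyclic carbonate); the two carbonate C–O bonds; C3–ring B (terminal epoxide plus aryl Grignard); the epoxide oxygen; and C1–C2 (aldehyde plus vinyl Grignard).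
Forward, the chain grows from the ring A aldehyde (C1) by a vinyl unit (C2, C3) and ring B is joined at C3. The only ring made is a temporary cis-1,3-dioxolan-2-one over O1–C1–C2–O2, which ring C then opens.
The enabling feature is that the vicinal oxygens O1 and O2 can share the future ester carbonyl carbon in a five-membered carbonate. The 2-methoxy oxygen of ring A can then hold the benzylic O1 alkoxide in a six-membered lithium chelate, so O1 leaves and the acyl group stays on O2.
Both stereocentres come from one Sharpless epoxidation run as a kinetic resolution with L-(+)-DIPT: C1 is selected and C2 is created. No later step breaks a C–O bond at C1 or C2.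

Key step: step 9

Assumption: 4-hydroxy-2-methoxybenzaldehyde, 4-bromophenol and 4-bromo-2,6-dimethoxyphenol are taken as commercial. TBS = tert-butyldimethylsilyl, TES = triethylsilyl, prenyl = 3-methylbut-2-en-1-yl.

Step 1
Reactants: 1 4-hydroxy-2-methoxybenzaldehyde
Product: 2 4-(tert-butyldimethylsilyloxy)-2-methoxybenzaldehyde
Conditions: TBSCl, imidazole, DMF, rt
Reagents that add atoms: tert-butyldimethylsilyl chloride, CC(C)(C)[Si](C)(C)Cl
Why: Imidazole-promoted silylation of a phenol gives an aryl silyl ether that should survive the organometallic and oxidative steps ahead and leave under buffered fluoride at the end.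

Step 2
Reactants: 2 4-(tert-butyldimethylsilyloxy)-2-methoxybenzaldehyde
Product: 3 racemic 1-[4-(tert-butyldimethylsilyloxy)-2-methoxyphenyl]prop-2-en-1-ol
Conditions: vinylMgBr (1.1 equiv), THF, −78 → 0 °C; aqueous work-up
Reagents that add atoms: vinylmagnesium bromide, C=C[Mg]Br
Why: Grignard 1,2-addition to an aromatic aldehyde should be clean because the silyl and methyl ethers are inert at low temperature; C1 is formed racemic on purpose and is sorted in step 3.

Step 3
Reactants: 3 racemic 1-[4-(tert-butyldimethylsilyloxy)-2-methoxyphenyl]prop-2-en-1-ol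
Product: 4 (S)-[4-(tert-butyldimethylsilyloxy)-2-methoxyphenyl][(R)-oxiran-2-yl]methanol (erythro epoxy alcohol)
Conditions: Ti(OiPr)4 (0.2 equiv), L-(+)-DIPT (0.24 equiv), TBHP (0.45 equiv, decane), 4 Å MS, CH2Cl2, −20 °C; triethanolamine work-up
Reagents that add atoms: tert-butyl hydroperoxide, CC(C)(C)OO
Why: In this Sharpless asymmetric epoxidation run as a kinetic resolution with L-(+)-DIPT, the (R)-carbinol is the fast-reacting enantiomer and takes oxygen on the face that gives the erythro epoxy alcohol, so C1 is selected (descriptor S after the change of CIP priorities) and C2 (R) is set by the titanium tartrate catalyst while the (S)-carbinol stays unreacted.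

Step 4
Reactants: 5 4-bromophenol
Product: 6 4-bromo-2-(3-methylbut-2-en-1-yl)phenol
Conditions: NaH (1.0 equiv), toluene, 0 °C → rt; prenyl bromide (1.0 equiv), rt
Reagents that add atoms: prenyl bromide (1-bromo-3-methylbut-2-ene), CC(C)=CCBr
Why: In this ortho-C-alkylation of a phenoxide, the tight sodium ion pair in a non-polar solvent shields oxygen, and the bromine blocks the para position, so carbon attack should occur only ortho.

Step 5
Reactants: 6 4-bromo-2-(3-methylbut-2-en-1-yl)phenol
Product: 7 [4-bromo-2-(3-methylbut-2-en-1-yl)phenoxy](tert-butyl)dimethylsilane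
Conditions: TBSCl, imidazole, DMF, rt
Reagents that add atoms: tert-butyldimethylsilyl chloride, CC(C)(C)[Si](C)(C)Cl
Why: Imidazole-promoted silylation of the phenol removes the acidic proton before metalation and prevents acid-induced closure of the prenylphenol to a chroman.

Step 6
Reactants: 7 [4-bromo-2-(3-methylbut-2-en-1-yl)phenoxy](tert-butyl)dimethylsilane; 4 (S)-[4-(tert-butyldimethylsilyloxy)-2-methoxyphenyl][(R)-oxiran-2-yl]methanol
Product: 10 (1S,2R)-1-[4-(tert-butyldimethylsilyloxy)-2-methoxyphenyl]-3-[4-(tert-butyldimethylsilyloxy)-3-(3-methylbut-2-en-1-yl)phenyl]propane-1,2-diol, via aryl Grignard 8 (not isolated), via bromomagnesium alkoxide 9 (not isolated)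
Conditions: 7 (1.3 equiv), Mg, THF, 40 °C; separately 4, MeMgBr (1.0 equiv), THF, −40 °C; combine, CuI (10 mol%), −40 → 0 °C; aqueous work-up
Reagents that add atoms: none
Why: Copper-catalysed Grignard opening of a terminal epoxide is an SN2 attack at the unsubstituted carbon C3 after sacrificial deprotonation of the carbinol, so neither C–O bond at C1 or C2 is touched and the erythro relation is carried into the diol.

Step 7
Reactants: 10 (1S,2R)-1-[4-(tert-butyldimethylsilyloxy)-2-methoxyphenyl]-3-[4-(tert-butyldimethylsilyloxy)-3-(3-methylbut-2-en-1-yl)phenyl]propane-1,2-diol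
Product: 11 (4S,5R)-4-[4-(tert-butyldimethylsilyloxy)-2-methoxyphenyl]-5-{[4-(tert-butyldimethylsilyloxy)-3-(3-methylbut-2-en-1-yl)phenyl]methyl}-1,3-dioxolan-2-one (cis)
Conditions: CDI (1.3 equiv), DMAP (cat.), CH2Cl2, rt
Reagents that add atoms: 1,1'-carbonyldiimidazole, O=C(n1ccnc1)n1ccnc1
Why: Carbonylation of a 1,2-diol with CDI (acyl imidazolide formation, then 5-exo-trig closure) touches only O–H bonds, so the erythro diol should map onto the cis-4,5-disubstituted carbonate with C1 and C2 unchanged.

Step 8
Reactants: 12 4-bromo-2,6-dimethoxyphenol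
Product: 13 (4-bromo-2,6-dimethoxyphenoxy)(tert-butyl)dimethylsilane
Conditions: TBSCl, imidazole, DMAP (cat.), DMF, 40 °C
Reagents that add atoms: tert-butyldimethylsilyl chloride, CC(C)(C)[Si](C)(C)Cl
Why: Imidazole-promoted silylation of the flanked phenol, helped by DMAP and gentle warming, removes the acidic proton before bromine–lithium exchange.

Step 9
Reactants: 13 (4-bromo-2,6-dimethoxyphenoxy)(tert-butyl)dimethylsilane; 11 cis-carbonate
Product: 17 (1S,2R)-1-[4-(tert-butyldimethylsilyloxy)-2-methoxyphenyl]-1-hydroxy-3-[4-(tert-butyldimethylsilyloxy)-3-(3-methylbut-2-en-1-yl)phenyl]propan-2-yl 4-(tert-butyldimethylsilyloxy)-3,5-dimethoxybenzoate, via aryllithium 14 (not isolated), via lithium hemiorthoester 15 (not isolated), via chelated lithium C1-alkoxide 16 (not isolated)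
Conditions: 13, n-BuLi (1.0 equiv), THF, −78 °C; cannulate into 11 (1.0 equiv), THF, −78 → −40 °C; AcOH, −78 °C
Reagents that add atoms: none
Why: Bromine–lithium exchange gives aryllithium 14, which adds once to the strained carbonate C=O of 11 (nucleophilic acyl addition) to give the lithium 2-aryl-1,3-dioxolan-2-olate 15, and this collapses by C–O cleavage, so that one C–C bond formation installs the syringoyl group, frees the diol and tells O1 from O2 at once. The closest known reaction type is the opening of cyclic carbonates of 1,2-diols by aryllithiums at −78 °C to give vicinal hydroxy benzoates. No ring is closed, the five-membered carbonate ring is opened, and no new stereocentre remains, because only acyl C–O bonds are made and broken, C1 (S) and C2 (R) are carried over from 11, and the transient orthoester carbon of 15 becomes planar again. The step needs regioselectivity between two secondary oxygens: O1 should leave because it gives the better stabilised benzylic alkoxide, held in 16 by lithium in a six-membered chelate (Li–O1–C1–C ipso–C ortho–OMe) with the 2-methoxy group of ring A, and because the acyl group then sits on the less crowded O2; since 15 and both ester alkoxides interconvert by 1,2-acyl shift, the short warming to −40 °C lets kinetic and thermodynamic preference point to the same isomer before the cold acetic acid quench freezes it. The step also needs mono-addition, which one equivalent of 14, the persistence of 15 at low temperature and the poor electrophilicity of an electron-rich syringate next to an alkoxide should secure. The aryl silyl ethers, methyl ethers and prenyl alkene are inert to an aryllithium at this temperature, and lithium para to the silyloxy group has no path for silyl migration to carbon.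

Step 10
Reactants: 17 tris-TBS ether of the target
Product: 18 eryvarinol B, (1S,2R)-1-hydroxy-1-(4-hydroxy-2-methoxyphenyl)-3-[4-hydroxy-3-(3-methylbut-2-en-1-yl)phenyl]propan-2-yl 4-hydroxy-3,5-dimethoxybenzoate
Conditions: TBAF (3.3 equiv), AcOH (3.5 equiv), THF, 0 °C
Reagents that add atoms: none
Why: Fluoride-induced cleavage of aryl silyl ethers is far faster than any reaction of the ester, and the acetic acid buffer keeps the phenols protonated, so O2→O1 acyl shift and quinone methide formation from the 4-hydroxybenzylic alcohol should be held back while C1 and C2 stay untouched.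

Compound list
1 | 4-hydroxy-2-methoxybenzaldehyde | COc1cc(O)ccc1C=O | starting material
2 | 4-(tert-butyldimethylsilyloxy)-2-methoxybenzaldehyde | COc1cc(O[Si](C)(C)C(C)(C)C)ccc1C=O | intermediate
3 | racemic 1-[4-(tert-butyldimethylsilyloxy)-2-methoxyphenyl]prop-2-en-1-ol | COc1cc(O[Si](C)(C)C(C)(C)C)ccc1C(O)C=C | intermediate
4 | (S)-[4-(tert-butyldimethylsilyloxy)-2-methoxyphenyl][(R)-oxiran-2-yl]methanol | COc1cc(O[Si](C)(C)C(C)(C)C)ccc1[C@H](O)[C@@H]1OC1 | intermediate
5 | 4-bromophenol | Oc1ccc(Br)cc1 | starting material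
6 | 4-bromo-2-(3-methylbut-2-en-1-yl)phenol | CC(C)=CCc1cc(Br)ccc1O | intermediate
7 | [4-bromo-2-(3-methylbut-2-en-1-yl)phenoxy](tert-butyl)dimethylsilane | CC(C)=CCc1cc(Br)ccc1O[Si](C)(C)C(C)(C)C | intermediate
8 | [4-(tert-butyldimethylsilyloxy)-3-(3-methylbut-2-en-1-yl)phenyl]magnesium bromide (not isolated) | CC(C)=CCc1cc([Mg]Br)ccc1O[Si](C)(C)C(C)(C)C | intermediate
9 | bromomagnesium alkoxide of 4 (not isolated) | COc1cc(O[Si](C)(C)C(C)(C)C)ccc1[C@H](O[Mg]Br)[C@@H]1OC1 | intermediate
10 | (1S,2R)-1-[4-(TBSO)-2-methoxyphenyl]-3-[4-(TBSO)-3-prenylphenyl]propane-1,2-diol | COc1cc(O[Si](C)(C)C(C)(C)C)ccc1[C@H](O)[C@@H](Cc1ccc(O[Si](C)(C)C(C)(C)C)c(CC=C(C)C)c1)O | intermediate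
11 | (4S,5R)-4-[4-(TBSO)-2-methoxyphenyl]-5-{[4-(TBSO)-3-prenylphenyl]methyl}-1,3-dioxolan-2-one (cis) | COc1cc(O[Si](C)(C)C(C)(C)C)ccc1[C@@H]1OC(=O)O[C@@H]1Cc1ccc(O[Si](C)(C)C(C)(C)C)c(CC=C(C)C)c1 | intermediate
12 | 4-bromo-2,6-dimethoxyphenol | COc1cc(Br)cc(OC)c1O | starting material
13 | (4-bromo-2,6-dimethoxyphenoxy)(tert-butyl)dimethylsilane | COc1cc(Br)cc(OC)c1O[Si](C)(C)C(C)(C)C | intermediate
14 | [4-(tert-butyldimethylsilyloxy)-3,5-dimethoxyphenyl]lithium (not isolated) | COc1cc([Li])cc(OC)c1O[Si](C)(C)C(C)(C)C | intermediate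
15 | lithium (4S,5R)-2-aryl-4,5-disubstituted-1,3-dioxolan-2-olate, configuration at C2 of the ring undefined (not isolated) | COc1cc(O[Si](C)(C)C(C)(C)C)ccc1[C@@H]1OC(O[Li])(c2cc(OC)c(O[Si](C)(C)C(C)(C)C)c(OC)c2)O[C@@H]1Cc1ccc(O[Si](C)(C)C(C)(C)C)c(CC=C(C)C)c1 | intermediate
16 | lithium C1-alkoxide of 17 (not isolated) | COc1cc(O[Si](C)(C)C(C)(C)C)ccc1[C@H](O[Li])[C@@H](Cc1ccc(O[Si](C)(C)C(C)(C)C)c(CC=C(C)C)c1)OC(=O)c1cc(OC)c(O[Si](C)(C)C(C)(C)C)c(OC)c1 | intermediate
17 | tris-TBS ether of eryvarinol B, (1S,2R) | COc1cc(O[Si](C)(C)C(C)(C)C)ccc1[C@H](O)[C@@H](Cc1ccc(O[Si](C)(C)C(C)(C)C)c(CC=C(C)C)c1)OC(=O)c1cc(OC)c(O[Si](C)(C)C(C)(C)C)c(OC)c1 | intermediate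
18 | eryvarinol B, (1S,2R) | COc1cc(O)ccc1[C@H](O)[C@@H](Cc1ccc(O)c(CC=C(C)C)c1)OC(=O)c1cc(OC)c(O)c(OC)c1 | target

Total step count: 10. Longest linear sequence: 7 (steps 1, 2, 3, 6, 7, 9, 10).

Steps most likely to fail

Step 9. Regiocontrol may be lost if O2 rather than O1 departs from the tetrahedral intermediate, or if the acyl group shifts during the quench. The aryllithium may also add a second time to the fresh ester. The fallback forms the same C(=O)–C(aryl) bond by a three-component palladium-catalysed alkoxycarbonylation on a substrate in which O1 is masked. It sets out from 4, which is silylated (TESCl, imidazole, CH2Cl2, 0 °C) to the triethylsilyl ether of the epoxy alcohol F1. Copper-catalysed opening with Grignard 8 (CuI cat., THF, −30 °C) gives the O1-TES C2-alcohol F2. This is coupled with aryl bromide 13 and carbon monoxide (Pd(OAc)2, Xantphos, Et3N, DMAP cat., CO 1 atm, toluene, 80 °C) to the tetrasilylated ester F3. Global desilylation (Et3N·3HF, THF, rt) brings the route back at 18.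

Step 3. The rate difference between the enantiomers of an ortho-methoxyaryl vinyl carbinol may be too small, and the monosubstituted alkene is epoxidised slowly. The electron-rich benzylic epoxy alcohol may ionise or open under titanium during the long reaction time, and only half of the material can be used. The fallback lets a lipase set C1 and leaves only the face of the alkene to the oxidant. It sets out from 3, which is acylated by immobilised Candida antarctica lipase B with vinyl acetate (MTBE, 30 °C), expected by the Kazlauskas rule to give the (R)-acetate F4. After separation from the unreacted (S)-alcohol, reduction (DIBAL-H, CH2Cl2, −78 °C) gives the (R)-allylic alcohol F5 without touching the aryl silyl ether. The matched Sharpless epoxidation (Ti(OiPr)4, L-(+)-DIPT, TBHP, 4 Å MS, CH2Cl2, −20 °C), taken to full conversion, brings the route back at 4.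

Step 4. O-alkylation and double alkylation may compete with ortho-C-alkylation of the ambident phenoxide, and the product may close to a chroman under acid during work-up. The fallback delivers the prenyl group by a sigmatropic shift that can only end ortho. It sets out from 5, which is O-alkylated with 3-chloro-3-methylbut-1-yne (CuCl2 cat., DBU, MeCN, 0 °C) to the 1,1-dimethylpropargyl ether F6. Semihydrogenation (H2, Lindlar catalyst, quinoline, EtOAc) gives the 1,1-dimethylallyl ether F7. An aromatic Claisen rearrangement (N,N-diethylaniline, 130–150 °C) brings the route back at 6.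

Further compounds
F1 | step 9 | (S)-[4-(TBSO)-2-methoxyphenyl][(R)-oxiran-2-yl]methyl triethylsilyl ether | COc1cc(O[Si](C)(C)C(C)(C)C)ccc1[C@H](O[Si](CC)(CC)CC)[C@@H]1OC1
F2 | step 9 | (1S,2R)-1-[4-(TBSO)-2-methoxyphenyl]-3-[4-(TBSO)-3-prenylphenyl]-1-(triethylsilyloxy)propan-2-ol | COc1cc(O[Si](C)(C)C(C)(C)C)ccc1[C@H](O[Si](CC)(CC)CC)[C@@H](Cc1ccc(O[Si](C)(C)C(C)(C)C)c(CC=C(C)C)c1)O
F3 | step 9 | (1S,2R)-1-[4-(TBSO)-2-methoxyphenyl]-3-[4-(TBSO)-3-prenylphenyl]-1-(triethylsilyloxy)propan-2-yl 4-(TBSO)-3,5-dimethoxybenzoate | COc1cc(O[Si](C)(C)C(C)(C)C)ccc1[C@H](O[Si](CC)(CC)CC)[C@@H](Cc1ccc(O[Si](C)(C)C(C)(C)C)c(CC=C(C)C)c1)OC(=O)c1cc(OC)c(O[Si](C)(C)C(C)(C)C)c(OC)c1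
F4 | step 3 | (R)-1-[4-(TBSO)-2-methoxyphenyl]prop-2-en-1-yl acetate | COc1cc(O[Si](C)(C)C(C)(C)C)ccc1[C@H](OC(C)=O)C=C
F5 | step 3 | (R)-1-[4-(TBSO)-2-methoxyphenyl]prop-2-en-1-ol | COc1cc(O[Si](C)(C)C(C)(C)C)ccc1[C@H](O)C=C
F6 | step 4 | 1-bromo-4-[(2-methylbut-3-yn-2-yl)oxy]benzene | C#CC(C)(C)Oc1ccc(Br)cc1
F7 | step 4 | 1-bromo-4-[(2-methylbut-3-en-2-yl)oxy]benzene | C=CC(C)(C)Oc1ccc(Br)cc1
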